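In the first minutes of each earlier run L grows slowly, at a rate that goes up with G, and later two of the runs jump.

| setting | midnight | autumn | winter | Thursday's | Wednesday's | Saturday's | Friday's | Sunday's |
|---|---|---|---|---|---|---|---|---|
| X | 0.11 M | 0.11 M | 0.11 M | 0.11 M | 0.11 M | 0.11 M | 0.11 M | 0.11 M |
| G | 1.2 equiv | 3.5 equiv | 12 equiv | 1.00 equiv | 2.00 equiv | 4.00 equiv | 8.00 equiv | 15.0 equiv |
| Z | 0.30 equiv | 0.30 equiv | 0.30 equiv | 0.300 equiv | 0.300 equiv | 0.300 equiv | 0.300 equiv | 0.300 equiv |
| remark | run made earlier | run made earlier | run made earlier |  |  |  |  |  |
| time |  |  |  | 8.0 min | 8.0 min | 8.0 min | 8.0 min | 8.0 min |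

| run | time / min | L / % |
|---|---|---|
| midnight | 1.00 | 4.2 |
| midnight | 2.00 | 7.9 |
| midnight | 3.00 | 10.4 |
| midnight | 4.00 | 11.9 |
| autumn | 1.00 | 10.1 |
| autumn | 2.00 | 16.8 |
| autumn | 3.00 | 21.0 |
| autumn | 4.00 | 78.5 |
| winter | 0.333 | 11.8 |
| winter | 0.667 | 18.2 |
| winter | 1.50 | 55.8 |
| winter | 4.00 | 7.5 |

(each reading ± 0.5 percentage points)

- the earlier runs were read with a standard deviation of 0.5 percentage points
- "hardly changes" means that all values lie within two and a half points (for a concentration: within two and a half percent of the largest)

1. amount of L at the end, in percent of the X charged for Thursday's, Wednesday's, Saturday's, Friday's, Sunday's, in this order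
2. how that number moves from the first to the last of them (rises all the way / falls all the way / rises, then falls / hardly changes / falls, then rises)

Two chemists dispute the row. The first holds to one step, X with G giving L, first order in each. She takes the midnight run, whose G is the lowest of the earlier runs, and reads 4.2 % in 1.00 min. That is a rate constant of 0.0420 /min at 1.2 equiv, scaled in proportion to G for the other flasks. Her L at the end then climbs from 24.4 % in Thursday's to 98.5 % in Sunday's.

The second points to the autumn run, where L goes from 21.0 % at 3.00 min to 78.5 % at 4.00 min. For him a slow phase ends in a switch, and afterwards “L is then destroyed by G”. His forecast for the row is 13 %, 50 %, 33 %, 2 % and 0.1 %, so the shape is rises, then falls.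

My own reckoning is a balance of Z, which is charged in the smaller amount, 0.300 equiv. I suppose that each X turned costs one Z and that the slow phase, the induction period, lasts until the charge of Z is used. With the first chemist's rate, Thursday's at 1.00 equiv gives 10.2 min. This is the switch time t_s, the time the one-step rate needs to turn a fraction of X equal to the charge of Z, and it goes inversely with G. It gives 2.91 min for the autumn run, a little before that run's jump, and 0.849 min for the winter run, inside the gap from 0.667 min to 1.50 min. Against the end at 8.0 min, this reckoning keeps Thursday's in the slow phase and puts the switch of Wednesday's earlier, at 5.10 min. I therefore side with the second chemist on the shape.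

The flasks give 16.4 %, 77.9 %, 32.3 %, 3.47 % and 0.0484 %, so the shape is rises, then falls. The second chemist wins on the shape, but for Wednesday's the flask gives 77.9 % against his 50 %. The first chemist's view keeps Thursday's, whose end lies short of t_s: she expects 75.6 % of X left there and 78 % stands, though L in Thursday's is 16.4 %, not her 24.4 %.

    Z + E ⇌ Q, settled at all times (K = 1.40 × 10⁵ /M)
    G + L → J (k = 0.0120 /M/s)
    X + G + E → L + 2 E (k = 5.60 /M²/s)
    X + G → L + E (k = 0.00530 /M/s)

In Thursday's, t_s of 10.2 min lies later than the end at 8.0 min: there 28 % of Z remains, the by-product E is 1.82 × 10⁻⁵ M, and the path X + G to L + E uses X 52 times as fast as the path through E. In Wednesday's, t_s of 5.10 min falls after 4.00 min and before 8.00 min, and across that interval Z drops from 23.4 % to 0.00944 % of its charge, E reaches 0.0757 M, and X left is 1.2 %.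

(The numbers in the tables were computed for an exercise, noise included.)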